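**Retrosynthetic overview**

- The target has two catechol rings, B and C, joined by the C5–C1' biaryl bond, and no stereocentre. Two CH2–CH2 bridges, one from C1 of ring B to ring A and one from C2' of ring C to ring D, both end in the same 3-methoxyphenyl ring; the strategy rests on this feature.
- The last disconnections are the four O–benzyl bonds and the two benzylic C–H bonds, which come from C–B(pin) groups on the anisole-side bridge carbons.
- Key disconnection: each bridge is cut on both sides of its two carbons. This gives a biaryl dibromide, two vinyl–B(pin) units and two 3-methoxyphenyl Grignard units, joined in one twofold conjunctive cross-coupling that forms four C–C bonds.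
- The dibromide comes from bromination of ring C at C2' after a Suzuki coupling at iodine. The ring B iodide is made from 4-bromo-2-methoxyphenol by ortho-iodination, demethylation and dibenzylation, and is coupled with 3,4-bis(benzyloxy)phenylboronic acid.
- No ring is formed. All four benzene rings are bought: ring B is functionalised first, ring C is attached next, and rings A and D are attached together in the key step.

Key step: step 6

Assumption: the two boron-bearing benzylic carbons formed in step 6 are not controlled, and compounds 11 and 12 are carried as stereoisomer mixtures; this is harmless because step 7 converts both carbons into CH2.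

**Step 1**
Reactants: 1 4-bromo-2-methoxyphenol
Product: 2 4-bromo-2-iodo-6-methoxyphenol
Conditions: N-iodosuccinimide, TsOH·H2O (cat.), MeCN, 0 °C → rt
Reagents that add atoms: N-iodosuccinimide, O=C1CCC(=O)N1I
Why: Electrophilic aromatic iodination: the free phenol directs ortho and para, the para carbon carries bromine, so iodine should enter at the one free ortho carbon.

**Step 2**
Reactants: 2 4-bromo-2-iodo-6-methoxyphenol
Product: 3 5-bromo-3-iodobenzene-1,2-diol
Conditions: BBr3, CH2Cl2, −78 °C → rt; then H2O
Reagents that add atoms: none
Why: Lewis-acid cleavage of the aryl methyl ether: BBr3 binds the methoxy oxygen and bromide removes the methyl group by SN2 attack, while the aryl C–Br and C–I bonds are not touched.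

**Step 3**
Reactants: 3 5-bromo-3-iodobenzene-1,2-diol
Product: 4 1,2-bis(benzyloxy)-5-bromo-3-iodobenzene
Conditions: BnBr (2.3 equiv), K2CO3, DMF, N2, rt → 50 °C
Reagents that add atoms: benzyl bromide, BrCc1ccccc1
Why: Twofold Williamson ether synthesis of the catechol with a reactive benzylic bromide, run under nitrogen so that the catechol is not oxidised before it is capped.

**Step 4**
Reactants: 4 1,2-bis(benzyloxy)-5-bromo-3-iodobenzene; 5 3,4-bis(benzyloxy)phenylboronic acid
Product: 6 1,2-bis(benzyloxy)-3-[3,4-bis(benzyloxy)phenyl]-5-bromobenzene
Conditions: Pd(PPh3)4 (cat.), Na2CO3 (aq.), toluene/EtOH, 70 °C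
Reagents that add atoms: none
Why: Suzuki–Miyaura coupling in which zerovalent palladium adds to the C–I bond much faster than to the C–Br bond, so with one equivalent of 5 at moderate temperature the biaryl bond should form at C5 of ring B and the C1 bromide should be kept.

**Step 5**
Reactants: 6 1,2-bis(benzyloxy)-3-[3,4-bis(benzyloxy)phenyl]-5-bromobenzene
Product: 7 1,2-bis(benzyloxy)-3-[4,5-bis(benzyloxy)-2-bromophenyl]-5-bromobenzene
Conditions: N-bromosuccinimide (1 equiv), DMF, 0 °C → rt, dark
Reagents that add atoms: N-bromosuccinimide, O=C1CCC(=O)N1Br
Why: Electrophilic aromatic bromination: ring C is the more electron-rich ring and its carbon para to the C5' benzyloxy group and ortho to the biaryl bond (C2' in target numbering) is the usual halogenation site of 4-substituted catechol diethers, whereas ring B is deactivated by bromine and its para-to-oxygen carbon is wedged between bromine and the aryl group.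

**Step 6**
Reactants: 7 1,2-bis(benzyloxy)-3-[4,5-bis(benzyloxy)-2-bromophenyl]-5-bromobenzene; 8 vinylboronic acid pinacol ester; 9 3-methoxyphenylmagnesium bromide (THF solution)
Product: 12 tetra-O-benzyl isoplagilin bis(pinacol boronate) carrying one B(pin) on each anisole-side bridge carbon (stereoisomer mixture), via boron ate complex 10 (not isolated), via monobridged aryl bromide 11 (not isolated)
Conditions: 8 (2.6 equiv) + 9 (2.4 equiv), THF, 0 °C → rt; then CF3SO3Na, 7 (1 equiv), Pd(OAc)2 (cat.), 1,1'-bis[bis(4-methoxy-3,5-dimethylphenyl)phosphino]-2,2'-bis[(dimethylamino)(phenyl)methyl]ferrocene (MandyPhos-type ligand, cat.), THF, 60 °C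
Reagents that add atoms: vinylboronic acid pinacol ester (second equivalent of 8), C=CB1OC(C)(C)C(C)(C)O1; 3-methoxyphenylmagnesium bromide (second equivalent of 9), COc1cccc([Mg]Br)c1
Why: Zerovalent palladium inserts into a C–Br bond of 7, CF3SO3Na removes the bromide so that the resulting cationic arylpalladium complex (divalent palladium) coordinates the vinyl group of ate complex 10, the 3-methoxyphenyl group then migrates from boron to the boron-bearing carbon while the terminal carbon bonds to palladium, and reductive elimination joins that CH2 to the core carbon; this should happen first at the unhindered C1 of ring B (giving 11) and then at C2' of ring C, so that two molecules of 10 are used up and four C–C bonds are formed. The closest known reaction is the palladium-catalysed conjunctive cross-coupling of Grignard-derived vinylboron ate complexes with aryl bromides and triflates, applied here to both bromides of one substrate. No ring is closed. Each coupling creates one boron-bearing benzylic stereocentre; the two centres are far apart and not controlled relative to each other, which is of no consequence because step 7 turns both into CH2. The step needs the 1,2-metallate shift to outrun direct aryl or vinyl transfer from boron to palladium (Suzuki-type products) at both sites, including the C2' bromide next to the biaryl bond; the wide-bite-angle ferrocene bisphosphine and the halide-free cationic palladium centre should secure this, and the excess of 10 should drive the slower second coupling. The benzyl and methyl ethers are inert, and the secondary benzylic B(pin) groups of the product should not transmetallate under these base-free conditions.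

**Step 7**
Reactants: 12 tetra-O-benzyl isoplagilin bis(pinacol boronate)
Product: 13 1,2-bis(benzyloxy)-3-{4,5-bis(benzyloxy)-2-[2-(3-methoxyphenyl)ethyl]phenyl}-5-[2-(3-methoxyphenyl)ethyl]benzene
Conditions: Bu4NF·3H2O (excess), toluene, 80 °C
Reagents that add atoms: none
Why: Fluoride-promoted protodeboronation of benzylic boronic esters: fluoride forms the boron ate complex and the water of hydration protonates the benzylic C–B bond, so both CH(B) carbons should become CH2 and the stereoisomer mixture should collapse to one compound.

**Step 8**
Reactants: 13 1,2-bis(benzyloxy)-3-{4,5-bis(benzyloxy)-2-[2-(3-methoxyphenyl)ethyl]phenyl}-5-[2-(3-methoxyphenyl)ethyl]benzene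
Product: 14 isoplagilin
Conditions: H2 (1 atm), palladium on carbon (Pd/C, 10%), EtOAc/MeOH, rt; work-up under N2
Reagents that add atoms: none
Why: Hydrogenolysis of the four benzyl aryl ethers over palladium on carbon, which should leave the aryl methyl ethers and the saturated bridges untouched and free both catechols.

**Compound list**

1 | 4-bromo-2-methoxyphenol | COc1cc(Br)ccc1O | starting material
2 | 4-bromo-2-iodo-6-methoxyphenol | COc1cc(Br)cc(I)c1O | intermediate
3 | 5-bromo-3-iodobenzene-1,2-diol | Oc1cc(Br)cc(I)c1O | intermediate
4 | 1,2-bis(benzyloxy)-5-bromo-3-iodobenzene | Brc1cc(I)c(OCc2ccccc2)c(OCc2ccccc2)c1 | intermediate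
5 | 3,4-bis(benzyloxy)phenylboronic acid | OB(O)c1ccc(OCc2ccccc2)c(OCc2ccccc2)c1 | starting material
6 | 1,2-bis(benzyloxy)-3-[3,4-bis(benzyloxy)phenyl]-5-bromobenzene | Brc1cc(OCc2ccccc2)c(OCc2ccccc2)c(-c2ccc(OCc3ccccc3)c(OCc3ccccc3)c2)c1 | intermediate
7 | 1,2-bis(benzyloxy)-3-[4,5-bis(benzyloxy)-2-bromophenyl]-5-bromobenzene | Brc1cc(OCc2ccccc2)c(OCc2ccccc2)c(-c2cc(OCc3ccccc3)c(OCc3ccccc3)cc2Br)c1 | intermediate
8 | vinylboronic acid pinacol ester | C=CB1OC(C)(C)C(C)(C)O1 | starting material
9 | 3-methoxyphenylmagnesium bromide | COc1cccc([Mg]Br)c1 | starting material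
10 | bromomagnesium (3-methoxyphenyl)(vinyl)(pinacolato)borate, ate complex | COc1cccc([B-]2(C=C)OC(C)(C)C(C)(C)O2)c1.[Mg+]Br | intermediate
11 | 2-{2-[3,4-bis(benzyloxy)-5-(4,5-bis(benzyloxy)-2-bromophenyl)phenyl]-1-(3-methoxyphenyl)ethyl}-4,4,5,5-tetramethyl-1,3,2-dioxaborolane (racemic) | COc1cccc(C(Cc2cc(OCc3ccccc3)c(OCc3ccccc3)c(-c3cc(OCc4ccccc4)c(OCc4ccccc4)cc3Br)c2)B2OC(C)(C)C(C)(C)O2)c1 | intermediate
12 | tetra-O-benzyl isoplagilin carrying a B(pin) group on each anisole-side bridge carbon (stereoisomer mixture, both centres undefined) | COc1cccc(C(Cc2cc(OCc3ccccc3)c(OCc3ccccc3)c(-c3cc(OCc4ccccc4)c(OCc4ccccc4)cc3CC(B3OC(C)(C)C(C)(C)O3)c3cccc(OC)c3)c2)B2OC(C)(C)C(C)(C)O2)c1 | intermediate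
13 | 1,2-bis(benzyloxy)-3-{4,5-bis(benzyloxy)-2-[2-(3-methoxyphenyl)ethyl]phenyl}-5-[2-(3-methoxyphenyl)ethyl]benzene | COc1cccc(CCc2cc(OCc3ccccc3)c(OCc3ccccc3)c(-c3cc(OCc4ccccc4)c(OCc4ccccc4)cc3CCc3cccc(OC)c3)c2)c1 | intermediate
14 | isoplagilin | COc1cccc(CCc2cc(O)c(O)c(-c3cc(O)c(O)cc3CCc3cccc(OC)c3)c2)c1 | target

**Step count**

Total steps: 8. Longest linear sequence: 8 steps (1 → 14).

**Steps most likely to fail**

Step 6. Direct transfer of the aryl or vinyl group from boron to palladium may compete with the metallate shift, and the second coupling at the hindered C2' bromide may stall or end in protodehalogenation. The fallback sets out from 7 and returns at 13. 1-Methoxy-3-vinylbenzene is hydroborated with 9-borabicyclo[3.3.1]nonane in THF to give 9-[2-(3-methoxyphenyl)ethyl]-9-borabicyclo[3.3.1]nonane F1. Without isolation, F1 is coupled twice with 7 in a B-alkyl Suzuki–Miyaura reaction (PdCl2(dppf), K3PO4 aq., THF/DMF, 65 °C), which would deliver both saturated bridges and give 13 directly; the route then continues with step 8.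

Step 7. Protonolysis of the secondary benzylic C–B bonds may be slow, since the carbanion character is stabilised by only one aryl group, and the reaction may stop after one boron has been removed. The fallback sets out from 12 and returns at 14. Both C–B bonds are oxidised with retention (NaBO3·4H2O, THF/H2O, rt) to the bis(benzylic alcohol) F2, a diol with one hydroxyl on each anisole-side bridge carbon. F2 is then hydrogenated over palladium on carbon (Pd/C) in AcOH with catalytic H2SO4 under H2 at 40 °C, which should cleave the two benzylic C–OH bonds and the four benzyl ethers in one operation and give 14.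

Step 5. Bromination may also occur on ring B or a second time on ring C, and the regioisomers would be hard to separate. The fallback fixes the halogen position before the biaryl bond is made; it sets out from 4 and returns at 7. Commercial 1,2-bis(benzyloxy)benzene is brominated twice (Br2, CH2Cl2, 0 °C) to 1,2-bis(benzyloxy)-4,5-dibromobenzene F3. A single bromine–magnesium exchange (iPrMgCl·LiCl, THF, −15 °C) gives [4,5-bis(benzyloxy)-2-bromophenyl]magnesium chloride F4. F4 is quenched with B(OMe)3 and hydrolysed with dilute HCl to (4,5-bis(benzyloxy)-2-bromophenyl)boronic acid F5. Suzuki–Miyaura coupling of F5 with 4 at the C–I bond (Pd(PPh3)4, Na2CO3 aq., toluene/EtOH, 60 °C) would give 7 without compound 6.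

**Further compounds**

F1 | step 6 | 9-[2-(3-methoxyphenyl)ethyl]-9-borabicyclo[3.3.1]nonane | COc1cccc(CCB2C3CCCC2CCC3)c1
F2 | step 7 | tetrabenzyl isoplagilin carrying a hydroxyl group on each anisole-side bridge carbon (stereoisomer mixture) | COc1cccc(C(O)Cc2cc(OCc3ccccc3)c(OCc3ccccc3)c(-c3cc(OCc4ccccc4)c(OCc4ccccc4)cc3CC(O)c3cccc(OC)c3)c2)c1
F3 | step 5 | 1,2-bis(benzyloxy)-4,5-dibromobenzene | Brc1cc(OCc2ccccc2)c(OCc2ccccc2)cc1Br
F4 | step 5 | [4,5-bis(benzyloxy)-2-bromophenyl]magnesium chloride | Cl[Mg]c1cc(OCc2ccccc2)c(OCc2ccccc2)cc1Br
F5 | step 5 | (4,5-bis(benzyloxy)-2-bromophenyl)boronic acid | OB(O)c1cc(OCc2ccccc2)c(OCc2ccccc2)cc1Br
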